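**Plan**

- Retrosynthesis: the two O‑methyl groups come off last; the cyclohexane is then opened at the bond between its two adjacent ring CH2 groups (the one next to the C=CH2 carbon and the one next to CHBr), and the chain is cut at the ArCH2–CH bond.
- Enabling feature: in the ring, bromine sits on the carbon between that CH2 and the quaternary CMe2 carbon, and the exocyclic methylene carbon is the other neighbour of the bond. A bromonium ion bridging CHBr/CH2, shielded at CHBr by CMe2, can therefore be opened at CH2 by the =CH2 end of a 2‑(silylmethyl)allyl unit, giving ring and exocyclic alkene in one event without breaking the C–Br bond.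
- Forward: benzylation of an N‑acyl oxazolidinone joins the aryl fragment to 3,3‑dimethylpent‑4‑enoic acid; hydroboration/lactonization, conversion of the lactone carbonyl into the allylsilane, oxidation and α‑bromination/reduction give the acyclic bromohydrin; its triflation closes the only carbocycle; oxidative demethylation and reduction finish.
- Stereochemistry: the CH(CH2Ar) centre comes from the (R)‑4‑benzyloxazolidinone auxiliary; the C–Br centre from catalyst‑controlled α‑bromination while that carbon is still an aldehyde α‑carbon; the ring closure creates no stereocentre and preserves both (cis, both equatorial in the chair).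

Key step: step 9

Remark: the catalyst enantiomer in step 8 is assigned from the steric‑shielding model (bromine delivered anti to the phenyl group on the ring carbon syn to the enamine double bond); if induction proved opposite, the (2S,5S) catalyst would be used.

**Route**

Step 1
Reactants: 1 4-bromo-2,5-dimethoxybenzaldehyde
Product: 2 (4-bromo-2,5-dimethoxyphenyl)methanol
Conditions: NaBH4, MeOH/THF, 0 °C
Reagents that add atoms: none
Why: Hydride reduction of the aryl aldehyde by NaBH4 is chemoselective, the aryl bromide and methyl ethers being inert.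

Step 2
Reactants: 2 (4-bromo-2,5-dimethoxyphenyl)methanol
Product: 3 1-bromo-4-(bromomethyl)-2,5-dimethoxybenzene
Conditions: PBr3, CH2Cl2, 0 °C → rt
Reagents that add atoms: phosphorus tribromide, BrP(Br)Br
Why: Standard PBr3 bromination of an electron-rich benzylic alcohol through its phosphite ester by SN2 displacement.

Step 3
Reactants: 4 3,3-dimethylpent-4-enoic acid; 5 (4R)-4-benzyl-1,3-oxazolidin-2-one
Product: 7 (4R)-4-benzyl-3-(3,3-dimethylpent-4-enoyl)-1,3-oxazolidin-2-one, via mixed pivalic anhydride 6 (not isolated)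
Conditions: t-BuCOCl, Et3N, THF, −20 °C; then LiCl, 5, −20 °C → rt
Reagents that add atoms: none
Why: N-Acylation of the oxazolidinone through the mixed anhydride, the nucleophile attacking the less hindered non-pivaloyl carbonyl under LiCl/Et3N activation.

Step 4
Reactants: 7 (4R)-4-benzyl-3-(3,3-dimethylpent-4-enoyl)-1,3-oxazolidin-2-one; 3 1-bromo-4-(bromomethyl)-2,5-dimethoxybenzene
Product: 9 (4R)-4-benzyl-3-{(2R)-2-[(4-bromo-2,5-dimethoxyphenyl)methyl]-3,3-dimethylpent-4-enoyl}-1,3-oxazolidin-2-one, via sodium Z-enolate 8 (not isolated)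
Conditions: NaN(SiMe3)2, THF, −78 °C; then 3, −78 → −20 °C
Reagents that add atoms: none
Why: Evans asymmetric alkylation, in which the chelated Z-enolate is benzylated on the face remote from the auxiliary's benzyl group, so that the (R)-auxiliary should set the (2R) centre that becomes the CH(CH2Ar) ring carbon; the reactive benzylic bromide offsets the neopentylic hindrance of the enolate.

Step 5
Reactants: 9 (4R)-4-benzyl-3-{(2R)-2-[(4-bromo-2,5-dimethoxyphenyl)methyl]-3,3-dimethylpent-4-enoyl}-1,3-oxazolidin-2-one
Product: 12 (3R)-3-[(4-bromo-2,5-dimethoxyphenyl)methyl]-4,4-dimethyloxan-2-one, via alkylborane 10 (not isolated), via hydroxy imide 11 (not isolated)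
Conditions: 9-BBN, THF, 0 °C → rt; then 30% H2O2, aq NaOAc, 0 °C → rt; then 1,8-diazabicyclo[5.4.0]undec-7-ene (cat.), CH2Cl2, rt
Reagents that add atoms: hydrogen peroxide, OO
Why: Anti-Markovnikov hydroboration–oxidation of the monosubstituted alkene (boron to the open terminal carbon, imide inert to 9-BBN) followed by base-catalysed N-to-O acyl transfer, a 6-exo-trig lactonization favoured by the gem-dimethyl group, which should release the auxiliary without touching the α-stereocentre.

Step 6
Reactants: 12 (3R)-3-[(4-bromo-2,5-dimethoxyphenyl)methyl]-4,4-dimethyloxan-2-one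
Product: 14 (4R)-4-[(4-bromo-2,5-dimethoxyphenyl)methyl]-3,3-dimethyl-5-[(trimethylsilyl)methyl]hex-5-en-1-ol, via bis-silyl diol 13 (not isolated)
Conditions: Me3SiCH2MgCl, CeCl3, THF, −78 °C → rt; then SiO2, CH2Cl2, rt
Reagents that add atoms: (trimethylsilylmethyl)magnesium chloride, C[Si](C)(C)C[Mg]Cl
Why: CeCl3-mediated double addition of the non-basic silylmethyl reagent to the lactone carbonyl (no enolization of the α-stereocentre) and acid-promoted Peterson elimination of the bis(β-silyl) carbinol on silica should give the 2-substituted allylsilane and free the primary alcohol in one operation.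

Step 7
Reactants: 14 (4R)-4-[(4-bromo-2,5-dimethoxyphenyl)methyl]-3,3-dimethyl-5-[(trimethylsilyl)methyl]hex-5-en-1-ol
Product: 15 (4R)-4-[(4-bromo-2,5-dimethoxyphenyl)methyl]-3,3-dimethyl-5-[(trimethylsilyl)methyl]hex-5-enal
Conditions: Dess–Martin periodinane, NaHCO3, CH2Cl2, 0 °C → rt
Reagents that add atoms: none
Why: Dess–Martin oxidation of the primary alcohol under buffered, non-acidic conditions that should leave the allylsilane and the electron-rich arene untouched.

Step 8
Reactants: 15 (4R)-4-[(4-bromo-2,5-dimethoxyphenyl)methyl]-3,3-dimethyl-5-[(trimethylsilyl)methyl]hex-5-enal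
Product: 17 (2S,4S)-2-bromo-4-[(4-bromo-2,5-dimethoxyphenyl)methyl]-3,3-dimethyl-5-[(trimethylsilyl)methyl]hex-5-en-1-ol, via bromo aldehyde 16 (not isolated)
Conditions: (2R,5R)-2,5-diphenylpyrrolidine (20 mol %), PhCO2H (20 mol %), 4,4-dibromo-2,6-di-tert-butylcyclohexa-2,5-dien-1-one, H2O (2 equiv), CH2Cl2/pentane, −40 °C; then NaBH4, MeOH, −40 → 0 °C
Reagents that add atoms: 4,4-dibromo-2,6-di-tert-butylcyclohexa-2,5-dien-1-one, CC(C)(C)C1=CC(Br)(Br)C=C(C(C)(C)C)C1=O
Why: Organocatalytic asymmetric α-bromination by enamine catalysis, in which the C2-symmetric amine shields one face of the aldehyde α-carbon so that the mild Br+ donor should deliver bromine under catalyst control to give the (S)-bromide (the activated aldehyde being far more nucleophilic in its catalytic form than the allylsilane or the arene); NaBH4 in the same flask reduces the configurationally labile α-bromo aldehyde before it can racemize.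

Step 9
Reactants: 17 (2S,4S)-2-bromo-4-[(4-bromo-2,5-dimethoxyphenyl)methyl]-3,3-dimethyl-5-[(trimethylsilyl)methyl]hex-5-en-1-ol
Product: 20 1-bromo-4-{[(1S,3R)-3-bromo-2,2-dimethyl-6-methylidenecyclohexyl]methyl}-2,5-dimethoxybenzene, via primary triflate 18 (not isolated), via bromonium triflate 19 (not isolated)
Conditions: (CF3SO2)2O, 2,6-di-tert-butyl-4-methylpyridine, CH2Cl2, −78 → 0 °C
Reagents that add atoms: none
Why: Proposed new method: O-triflation gives 18, whose β-bromine expels triflate from the backside to form the bromiranium ion 19 without touching the C–Br stereocentre, and the =CH2 terminus of the 2-substituted allylsilane then opens 19 at its primary carbon, the β-silyl cation collapsing by loss of the silyl group to the exocyclic methylene. The closest known reaction types are allylsilane-terminated epoxide and halonium cation–olefin cyclizations and the enantiospecific generation of bromonium ions from enantiopure β-bromo alcohol derivatives by neighbouring-group ionization; new here is carbon capture at the unsubstituted carbon of a monosubstituted bromonium ion. The six-membered ring should close through a chair, endo with respect to both the allylsilane double bond and the bromonium ion (both of its carbons become ring members), which equals a 6-exo-tet displacement at CH2–OTf if 19 is only a tight ion pair. No stereocentre is created: the bromide carbon keeps its configuration because only the primary carbon undergoes substitution, and the CH(CH2Ar) centre is a spectator whose cis relationship to bromine lets both substituents sit equatorial in the chair. The step needs attack at the primary and not the secondary bromonium carbon, and C–C bond formation and not transfer of Br+ to the allylsilane; the first is secured by the quaternary CMe2 carbon, which makes the secondary carbon neopentylic and would force a five-membered ring, the second by the absence of any free electrophilic bromine source and by the irreversible loss of silicon.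

Step 10
Reactants: 20 1-bromo-4-{[(1S,3R)-3-bromo-2,2-dimethyl-6-methylidenecyclohexyl]methyl}-2,5-dimethoxybenzene
Product: 21 2-bromo-5-{[(1S,3R)-3-bromo-2,2-dimethyl-6-methylidenecyclohexyl]methyl}cyclohexa-2,5-diene-1,4-dione
Conditions: (NH4)2Ce(NO3)6, MeCN/H2O, 0 °C
Reagents that add atoms: water, O
Why: Oxidative demethylation of the 1,4-dimethoxyarene by single-electron oxidation with tetravalent cerium (water supplying the quinone oxygens) is fast at 0 °C and should spare the 1,1-disubstituted alkene and both bromides.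

Step 11
Reactants: 21 2-bromo-5-{[(1S,3R)-3-bromo-2,2-dimethyl-6-methylidenecyclohexyl]methyl}cyclohexa-2,5-diene-1,4-dione
Product: 22 cyclocymopol, 2-bromo-5-{[(1S,3R)-3-bromo-2,2-dimethyl-6-methylidenecyclohexyl]methyl}benzene-1,4-diol
Conditions: Na2S2O4, THF/H2O, rt
Reagents that add atoms: none
Why: Two-electron reduction of the quinone by dithionite under neutral conditions should give the hydroquinone without affecting the alkene or the alkyl bromide.

**Compound list**

1 | 4-bromo-2,5-dimethoxybenzaldehyde | O=Cc1cc(OC)c(Br)cc1OC | starting material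
2 | (4-bromo-2,5-dimethoxyphenyl)methanol | OCc1cc(OC)c(Br)cc1OC | intermediate
3 | 1-bromo-4-(bromomethyl)-2,5-dimethoxybenzene | BrCc1cc(OC)c(Br)cc1OC | intermediate
4 | 3,3-dimethylpent-4-enoic acid | C=CC(C)(C)CC(=O)O | starting material
5 | (4R)-4-benzyl-1,3-oxazolidin-2-one | O=C1N[C@H](Cc2ccccc2)CO1 | starting material
6 | 3,3-dimethylpent-4-enoic 2,2-dimethylpropanoic anhydride | C=CC(C)(C)CC(=O)OC(=O)C(C)(C)C | intermediate
7 | (4R)-4-benzyl-3-(3,3-dimethylpent-4-enoyl)-1,3-oxazolidin-2-one | C=CC(C)(C)CC(=O)N1[C@H](Cc2ccccc2)COC1=O | intermediate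
8 | sodium (Z)-enolate of 7 | C=CC(C)(C)/C=C(\[O-])N1[C@H](Cc2ccccc2)COC1=O.[Na+] | intermediate
9 | (4R)-4-benzyl-3-{(2R)-2-[(4-bromo-2,5-dimethoxyphenyl)methyl]-3,3-dimethylpent-4-enoyl}-1,3-oxazolidin-2-one | C=CC(C)(C)[C@@H](Cc1cc(OC)c(Br)cc1OC)C(=O)N1[C@H](Cc2ccccc2)COC1=O | intermediate
10 | (4R)-4-benzyl-3-{(2R)-5-(9-borabicyclo[3.3.1]nonan-9-yl)-2-[(4-bromo-2,5-dimethoxyphenyl)methyl]-3,3-dimethylpentanoyl}-1,3-oxazolidin-2-one | O=C1OC[C@@H](Cc2ccccc2)N1C(=O)[C@H](Cc1cc(OC)c(Br)cc1OC)C(C)(C)CCB1C2CCCC1CCC2 | intermediate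
11 | (4R)-4-benzyl-3-{(2R)-2-[(4-bromo-2,5-dimethoxyphenyl)methyl]-5-hydroxy-3,3-dimethylpentanoyl}-1,3-oxazolidin-2-one | OCCC(C)(C)[C@@H](Cc1cc(OC)c(Br)cc1OC)C(=O)N1[C@H](Cc2ccccc2)COC1=O | intermediate
12 | (3R)-3-[(4-bromo-2,5-dimethoxyphenyl)methyl]-4,4-dimethyloxan-2-one | O=C1OCCC(C)(C)[C@H]1Cc1cc(OC)c(Br)cc1OC | intermediate
13 | (4R)-4-[(4-bromo-2,5-dimethoxyphenyl)methyl]-3,3-dimethyl-6-(trimethylsilyl)-5-[(trimethylsilyl)methyl]hexane-1,5-diol | OCCC(C)(C)[C@@H](Cc1cc(OC)c(Br)cc1OC)C(O)(C[Si](C)(C)C)C[Si](C)(C)C | intermediate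
14 | (4R)-4-[(4-bromo-2,5-dimethoxyphenyl)methyl]-3,3-dimethyl-5-[(trimethylsilyl)methyl]hex-5-en-1-ol | OCCC(C)(C)[C@@H](Cc1cc(OC)c(Br)cc1OC)C(=C)C[Si](C)(C)C | intermediate
15 | (4R)-4-[(4-bromo-2,5-dimethoxyphenyl)methyl]-3,3-dimethyl-5-[(trimethylsilyl)methyl]hex-5-enal | O=CCC(C)(C)[C@@H](Cc1cc(OC)c(Br)cc1OC)C(=C)C[Si](C)(C)C | intermediate
16 | (2S,4S)-2-bromo-4-[(4-bromo-2,5-dimethoxyphenyl)methyl]-3,3-dimethyl-5-[(trimethylsilyl)methyl]hex-5-enal | O=C[C@@H](Br)C(C)(C)[C@@H](Cc1cc(OC)c(Br)cc1OC)C(=C)C[Si](C)(C)C | intermediate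
17 | (2S,4S)-2-bromo-4-[(4-bromo-2,5-dimethoxyphenyl)methyl]-3,3-dimethyl-5-[(trimethylsilyl)methyl]hex-5-en-1-ol | OC[C@@H](Br)C(C)(C)[C@@H](Cc1cc(OC)c(Br)cc1OC)C(=C)C[Si](C)(C)C | intermediate
18 | (2S,4S)-2-bromo-4-[(4-bromo-2,5-dimethoxyphenyl)methyl]-3,3-dimethyl-5-[(trimethylsilyl)methyl]hex-5-en-1-yl trifluoromethanesulfonate | FC(F)(F)S(=O)(=O)OC[C@@H](Br)C(C)(C)[C@@H](Cc1cc(OC)c(Br)cc1OC)C(=C)C[Si](C)(C)C | intermediate
19 | (2S)-2-{(3S)-3-[(4-bromo-2,5-dimethoxyphenyl)methyl]-2-methyl-4-[(trimethylsilyl)methyl]pent-4-en-2-yl}bromiran-1-ium trifluoromethanesulfonate | C1[Br+][C@H]1C(C)(C)[C@@H](Cc2cc(OC)c(Br)cc2OC)C(=C)C[Si](C)(C)C.[O-]S(=O)(=O)C(F)(F)F | intermediate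
20 | 1-bromo-4-{[(1S,3R)-3-bromo-2,2-dimethyl-6-methylidenecyclohexyl]methyl}-2,5-dimethoxybenzene | C=C1CC[C@@H](Br)C(C)(C)[C@H]1Cc1cc(OC)c(Br)cc1OC | intermediate
21 | 2-bromo-5-{[(1S,3R)-3-bromo-2,2-dimethyl-6-methylidenecyclohexyl]methyl}cyclohexa-2,5-diene-1,4-dione | C=C1CC[C@@H](Br)C(C)(C)[C@H]1CC1=CC(=O)C(Br)=CC1=O | intermediate
22 | cyclocymopol, 2-bromo-5-{[(1S,3R)-3-bromo-2,2-dimethyl-6-methylidenecyclohexyl]methyl}benzene-1,4-diol | C=C1CC[C@@H](Br)C(C)(C)[C@H]1Cc1cc(O)c(Br)cc1O | target

**Summary and risks**

Total step count: 11. Longest linear sequence: 10 steps (steps 1, 2 and 4–11, from 4-bromo-2,5-dimethoxybenzaldehyde); 9 steps from 3,3-dimethylpent-4-enoic acid.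

Steps most likely to fail:

1. Step 9 (Proposed new method). The bromonium ion may be opened at its secondary carbon or suffer a methyl shift from the neopentylic position. Br+ may be transferred to the allylsilane double bond instead of C–C bond formation. The primary triflate may alkylate intermolecularly. Fallback (known chemistry), setting out from 17 and returning at 20: K2CO3 in MeOH should close the terminal epoxide F1 by displacement of bromide, with inversion at the former C–Br carbon. BF3·OEt2 in CH2Cl2 at −78 °C should then effect a Lewis acid-promoted epoxide–allylsilane cyclization at the unhindered primary epoxide carbon, giving the axial cyclohexanol F2, whose hydroxyl is trans to the arylmethyl group. Appel bromination (PPh3, CBr4, CH2Cl2) with inversion should then give 20.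

2. Step 8. The bromine donor may be consumed by the allylsilane (bromodesilylation). The acid co-catalyst may trigger a Mannich-type closure of the transient iminium ion onto the allylsilane. Facial selectivity may erode through mismatch with the neighbouring stereocentre, or the α-bromo aldehyde may racemize before reduction. Fallback, setting out from 11 (isolated by leaving out the base treatment of step 5) and returning at 17: Dess–Martin oxidation should give the aldehyde imide F3. The same catalytic bromination and NaBH4 reduction, now with no allylsilane in the molecule, should give the bromohydrin imide F4. Catalytic 1,8-diazabicyclo[5.4.0]undec-7-ene should lactonize it, with loss of the auxiliary, to the bromolactone F5. CeCl3-mediated double addition of Me3SiCH2MgCl and Peterson elimination on silica, as in step 6, should then give 17.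

3. Step 6. Addition may stall after the first equivalent at the hindered β-silyl ketone (enolization instead of second addition), or Peterson elimination may be incomplete. Fallback, setting out from 12 and returning at 14: one equivalent of Me3SiCH2Li in THF at −78 °C should stop at the ketone stage and give, after work-up, the silyl hydroxy ketone F6. Takai–Lombardo methylenation (Zn, CH2Br2, TiCl4, THF/CH2Cl2, 0 °C → rt), which tolerates free hydroxyl groups and hindered enolizable ketones, should then convert the carbonyl group into the 1,1-disubstituted alkene of 14.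

**Further compounds**

F1 | step 9 | (2R)-2-{(3R)-3-[(4-bromo-2,5-dimethoxyphenyl)methyl]-2-methyl-4-[(trimethylsilyl)methyl]pent-4-en-2-yl}oxirane | C1O[C@@H]1C(C)(C)[C@@H](Cc2cc(OC)c(Br)cc2OC)C(=C)C[Si](C)(C)C
F2 | step 9 | (1S,3S)-3-[(4-bromo-2,5-dimethoxyphenyl)methyl]-2,2-dimethyl-4-methylidenecyclohexan-1-ol | C=C1CC[C@H](O)C(C)(C)[C@H]1Cc1cc(OC)c(Br)cc1OC
F3 | step 8 | (4R)-5-[(4R)-4-benzyl-2-oxo-1,3-oxazolidin-3-yl]-4-[(4-bromo-2,5-dimethoxyphenyl)methyl]-3,3-dimethyl-5-oxopentanal | O=CCC(C)(C)[C@@H](Cc1cc(OC)c(Br)cc1OC)C(=O)N1[C@H](Cc2ccccc2)COC1=O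
F4 | step 8 | (4R)-4-benzyl-3-{(2R,4S)-4-bromo-2-[(4-bromo-2,5-dimethoxyphenyl)methyl]-5-hydroxy-3,3-dimethylpentanoyl}-1,3-oxazolidin-2-one | OC[C@@H](Br)C(C)(C)[C@@H](Cc1cc(OC)c(Br)cc1OC)C(=O)N1[C@H](Cc2ccccc2)COC1=O
F5 | step 8 | (3R,5S)-5-bromo-3-[(4-bromo-2,5-dimethoxyphenyl)methyl]-4,4-dimethyloxan-2-one | O=C1OC[C@@H](Br)C(C)(C)[C@H]1Cc1cc(OC)c(Br)cc1OC
F6 | step 6 | (3R)-3-[(4-bromo-2,5-dimethoxyphenyl)methyl]-6-hydroxy-4,4-dimethyl-1-(trimethylsilyl)hexan-2-one | OCCC(C)(C)[C@@H](Cc1cc(OC)c(Br)cc1OC)C(=O)C[Si](C)(C)C
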